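The numbers in the tables are simulated from invented constants; the scatter is artificial.

The trap lay in the name: a transfer agent seems to start a fresh chain each time it acts, and every chain counted lowers the average. I had to choose the agent charge for the next flask, so I needed the chain length each charge gives.

| setting | dusk | midnight | noon | flask |
|---|---|---|---|---|
| free monomer | 0.067 M | 0.15 M | 0.10 M | 0.10 M |
| transfer agent | 3 mM | 3 mM | 4.5 mM | 3.00 mM |
| initiator | 2.5 mM | 2.5 mM | 2.5 mM | 2.5 mM |
| remark | run made earlier | run made earlier | run made earlier |  |
| time |  |  |  | 15 h |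

| run | time / h | monomer in chains / % | free monomer / % |
|---|---|---|---|
| dusk | 0.500 | 11.1 | 89.9 |
| dusk | 1.33 | 24.7 | 72.1 |
| dusk | 2.50 | 36.0 | 61.6 |
| dusk | 4.00 | 41.2 | 54.1 |
| dusk | 5.00 | 42.5 | 54.2 |
| dusk | 8.00 | 45.1 | 50.1 |
| dusk | 10.0 | 46.2 | 50.9 |
| midnight | 1.33 | 29.4 | 70.4 |
| midnight | 2.50 | 36.9 | 61.0 |
| midnight | 4.00 | 43.3 | 57.0 |
| midnight | 5.00 | 42.3 | 57.2 |
| midnight | 6.00 | 43.1 | 55.4 |
| midnight | 8.00 | 43.6 | 53.7 |
| midnight | 10.0 | 43.9 | 52.1 |
| noon | 2.00 | 24.8 | 72.8 |
| noon | 4.00 | 27.4 | 71.2 |
| noon | 5.00 | 26.5 | 71.9 |
| noon | 8.00 | 27.1 | 70.3 |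
| noon | 10.0 | 27.5 | 69.5 |

(each reading ± 1 percentage point)

- the average divides the monomer in chains by the number of chains begun, living and dead together
- the earlier runs do not show the number of chains; that part of a forecast is a guess

1. average number of monomer units in a chain (chains begun, living or dead) at 15 h
2. part of the free monomer that has reacted at 15 h

Monomer in chains had levelled off: between their last two readings, dusk rose 1.1 percentage points and midnight 0.3 points, against a scatter of 1 point. Those runs ended at 46.2% and 43.9%, and their monomer charges lie on either side of the flask's, so I took the mean. I guessed that each chain began on one initiator, none on the agent, and that the whole initiator charge began chains: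

plateau length = 45.0% × 0.10 M ÷ 2.5 mM = 18.0

This plateau length, monomer in chains at the plateau per initiator charged, was my yardstick. Noon's 27.5% at 4.5 mM of agent gives 11.0, shorter than that, so I kept the agent at 3.00 mM and left the flask to 15 h.

The forecast gave 14 and 51.5%, saying “Chains begun is a guess”; my length is longer than its figure.

The flask gave 17.9 and 49.6%.

    living end → dead end (k = 0.0450 h⁻¹)
    free monomer → uncatalysed product (k = 0.00520 h⁻¹)
    living end + transfer agent → dead chain (kL = 690 L mol⁻¹ h⁻¹)
    free monomer + initiator → living end + monomer in chains (k = 31.0 L mol⁻¹ h⁻¹)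
    free monomer + living end → monomer in chains + living end, rate k5*[living end]*[free monomer] (k = 250 L mol⁻¹ h⁻¹)
    monomer in chains → over-reaction product (k = 7.80 × 10⁻⁴ h⁻¹)

At 15.0 h the flask held 0% of its initiator, and its dead chains, dead ends and living ends came to 2.50 mM, so its 17.9 stood beside my 18.0. The chains stayed this long because the initiator fell and the agent was consumed: with initiator held level the flask gave 10.5, with agent held level 10.9. A neighbouring flask charged with 6.3 × 10⁻⁴ M of initiator held 0% of it at the end and 8.44% monomer in chains, so the same division gives 13.4, and it gave 13.4.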